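**Strategy.** Everything rests on disconnecting the decalin at C5–C10 and C7–C8 (labdane numbering). A single base-mediated Michael/aldol-condensation cascade, in which the C6 methyl ketone acts twice as donor (via C5, then C7) towards the C10=C9–C8(=O) unit, closes rings A and B at once. It exploits the 1,5-related oxygens on C6 and C8 of ring B and the cis pair C20/O12, tied as a δ-lactone. The precursor is therefore a monocyclic 3-alkyl-4-acetyl-5,6-dihydropyran-2-one; its C12 stereocentre directs C10, the lactone locks C9, and later reduction releases the 12- and 20-hydroxyls. Enone epoxidation and reductive opening then set C8.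

Key step: step 14

Remark (assumption): labdane numbering is used throughout (decalin C1–C10, C20 on C10, side chain C11–C16, C17 on C8); the facial sense of (+)-Ipc2B(allyl) and of the Pd/bisphosphine etherification is taken as stated, the antipodal reagent or ligand being used otherwise.

**Ring-A fragment**

Step 1
Reactants: 1 2,2-dimethylpent-4-enal
Product: 2 2,2-dimethyl-4-oxopentanal
Conditions: PdCl2 (cat.), CuCl, O2 (1 atm), DMF/H2O, rt
Reagents that add atoms: water, O
Why: Tsuji–Wacker oxidation, in which Markovnikov hydroxypalladation of the terminal alkene gives the methyl ketone (future C6/C7) while the α-quaternary aldehyde is left alone.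

Step 2
Reactants: 2 2,2-dimethyl-4-oxopentanal
Product: 3 (5R)-5-hydroxy-4,4-dimethyloct-7-en-2-one
Conditions: (+)-Ipc2B(allyl), Et2O, −78 °C; then NaOH, H2O2, 0 °C
Reagents that add atoms: (+)-B-allyldiisopinocampheylborane, C=CCB([C@H]1C[C@H]2C[C@@H]([C@@H]1C)C2(C)C)[C@H]1C[C@H]2C[C@@H]([C@@H]1C)C2(C)C
Why: Brown allylation through a chair-like six-membered transition state should add allyl to the aldehyde only (the ketone is inert at −78 °C), the isopinocampheyl groups setting the carbinol (future C3) as R.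

Step 3
Reactants: 3 (5R)-5-hydroxy-4,4-dimethyloct-7-en-2-one
Product: 4 (5R)-5-[(4-methoxybenzyl)oxy]-4,4-dimethyloct-7-en-2-one
Conditions: 2-(4-methoxybenzyloxy)-4-methylquinoline, MeOTf, MgO, PhCF3, 0 °C → rt
Reagents that add atoms: 2-[(4-methoxybenzyl)oxy]-4-methylquinoline, COc1ccc(COc2cc(C)c3ccccc3n2)cc1
Why: Neutral 4-methoxybenzyl transfer from the N-methylated alkoxyquinolinium salt formed in the flask etherifies the hindered secondary alcohol without the acid or base that would turn the γ-hydroxy ketone into a cyclic enol ether or an enolate.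

Step 4
Reactants: 4 (5R)-5-[(4-methoxybenzyl)oxy]-4,4-dimethyloct-7-en-2-one
Product: 5 (3R)-3-[(4-methoxybenzyl)oxy]-4,4-dimethyl-6-oxoheptanal
Conditions: O3, CH2Cl2, −78 °C (Sudan Red 7B end point); then PPh3
Reagents that add atoms: ozone, [O-][O+]=O
Why: Ozonolysis with reductive work-up cleaves the only C=C bond (the anisyl ring reacts far more slowly) and unveils the C1 aldehyde.

**Side-chain lactone fragment**

Step 5
Reactants: 6 2-methyl-2-vinyloxirane (racemic), 7 4-methoxybenzyl alcohol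
Product: 8 (2R)-2-[(4-methoxybenzyl)oxy]-2-methylbut-3-en-1-ol
Conditions: Pd2(dba)3·CHCl3 (1 mol %), N,N′-bis(2-diphenylphosphinobenzoyl)-trans-1,2-diaminocyclohexane [enantiomer giving (R)-8] (3 mol %), BEt3 (1 mol %), CH2Cl2, rt
Reagents that add atoms: none
Why: Pd-catalysed dynamic kinetic asymmetric allylic etherification (Tsuji–Trost type), in which the interconverting π-allyl complexes from the racemic epoxide are captured at the tertiary terminus by boron-templated delivery of the alcohol, the ligand setting the quaternary centre (future C13).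

Step 6
Reactants: 8 (2R)-2-[(4-methoxybenzyl)oxy]-2-methylbut-3-en-1-ol
Product: 9 (2R)-2-[(4-methoxybenzyl)oxy]-2-methylbut-3-enal
Conditions: TEMPO (cat.), PhI(OAc)2, CH2Cl2, rt
Reagents that add atoms: none
Why: Oxoammonium-mediated oxidation of the primary alcohol stops at the aldehyde, which has no α-hydrogen and so cannot epimerise or conjugate.

Step 7
Reactants: 9 (2R)-2-[(4-methoxybenzyl)oxy]-2-methylbut-3-enal
Product: 10 (3R)-3-[(4-methoxybenzyl)oxy]-3-methylpent-1-en-4-yne
Conditions: dimethyl (1-diazo-2-oxopropyl)phosphonate, K2CO3, MeOH, 0 °C → rt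
Reagents that add atoms: dimethyl (1-diazo-2-oxopropyl)phosphonate, COP(=O)(OC)C(=[N+]=[N-])C(C)=O
Why: Seyferth–Gilbert homologation with the Ohira–Bestmann reagent converts the aldehyde into the terminal alkyne (future C14–C15) under mild base without touching the quaternary centre.

Step 8
Reactants: 10 (3R)-3-[(4-methoxybenzyl)oxy]-3-methylpent-1-en-4-yne
Product: 11 (2S)-2-[(4-methoxybenzyl)oxy]-2-methylbut-3-ynal
Conditions: O3, CH2Cl2, −78 °C (Sudan Red 7B end point); then PPh3
Reagents that add atoms: ozone, [O-][O+]=O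
Why: Ozonolysis discriminates the alkene from the much less reactive alkyne and turns the former vinyl carbon into the C12 aldehyde, the descriptor changing to S only through the priority switch.

Step 9
Reactants: 11 (2S)-2-[(4-methoxybenzyl)oxy]-2-methylbut-3-ynal, 12 1-methoxy-1,3-bis(trimethylsilyloxy)buta-1,3-diene
Product: 14 (6R)-4-hydroxy-6-{(2S)-2-[(4-methoxybenzyl)oxy]but-3-yn-2-yl}-5,6-dihydro-2H-pyran-2-one, via hydroxy keto ester 13 (not isolated)
Conditions: MgBr2·OEt2, CH2Cl2, −78 → −40 °C; aq. NH4Cl; then K2CO3, MeOH, rt; HCl to pH 3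
Reagents that add atoms: none
Why: Chelation-controlled vinylogous Mukaiyama aldol, in which magnesium bridges the aldehyde and ether oxygens and the dienolate terminus attacks the face flanked by the slim ethynyl group and not the methyl group (Cram-chelate model), should set C12 as R, after which base-mediated lactonisation closes the pyran-2,4-dione.

Step 10
Reactants: 14 (6R)-4-hydroxy-6-{(2S)-2-[(4-methoxybenzyl)oxy]but-3-yn-2-yl}-5,6-dihydro-2H-pyran-2-one
Product: 15 (6R)-4-hydroxy-6-{(2S)-2-[(4-methoxybenzyl)oxy]but-3-en-2-yl}-5,6-dihydro-2H-pyran-2-one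
Conditions: H2 (1 atm), Pd/CaCO3 poisoned with Pb(OAc)2 (Lindlar catalyst), quinoline, EtOAc, rt
Reagents that add atoms: none
Why: Lindlar semihydrogenation should stop at the vinyl group (C14=C15) and leaves the benzylic ethers intact.

**Union and elaboration**

Step 11
Reactants: 15 (6R)-4-hydroxy-6-{(2S)-2-[(4-methoxybenzyl)oxy]but-3-en-2-yl}-5,6-dihydro-2H-pyran-2-one, 5 (3R)-3-[(4-methoxybenzyl)oxy]-4,4-dimethyl-6-oxoheptanal
Product: 17 (6R)-4-hydroxy-3-{(3R)-3-[(4-methoxybenzyl)oxy]-4,4-dimethyl-6-oxoheptyl}-6-{(2S)-2-[(4-methoxybenzyl)oxy]but-3-en-2-yl}-5,6-dihydro-2H-pyran-2-one, via Knoevenagel adduct 16 (not isolated)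
Conditions: diethyl 1,4-dihydro-2,6-dimethylpyridine-3,5-dicarboxylate (Hantzsch ester), L-proline (10 mol %), CH2Cl2, rt
Reagents that add atoms: none
Why: Organocatalytic reductive alkylation, in which Knoevenagel condensation of the acidic cyclic 1,3-dicarbonyl with the aldehyde is followed at once by conjugate hydride transfer from the dihydropyridine, should give clean C-alkylation (the C1–C10 bond) and spare the methyl ketone.

Step 12
Reactants: 17 (6R)-4-hydroxy-3-{(3R)-3-[(4-methoxybenzyl)oxy]-4,4-dimethyl-6-oxoheptyl}-6-{(2S)-2-[(4-methoxybenzyl)oxy]but-3-en-2-yl}-5,6-dihydro-2H-pyran-2-one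
Product: 18 (6R)-3-{(3R)-3-[(4-methoxybenzyl)oxy]-4,4-dimethyl-6-oxoheptyl}-6-{(2S)-2-[(4-methoxybenzyl)oxy]but-3-en-2-yl}-2-oxo-5,6-dihydro-2H-pyran-4-yl trifluoromethanesulfonate
Conditions: Tf2O, Et3N, CH2Cl2, −78 °C
Reagents that add atoms: trifluoromethanesulfonic anhydride, O=S(=O)(OS(=O)(=O)C(F)(F)F)C(F)(F)F
Why: O-Sulfonylation of the vinylogous acid (enol triflate formation) is far faster than enolisation of the side-chain methyl ketone at −78 °C.

Step 13
Reactants: 18 (6R)-3-{(3R)-3-[(4-methoxybenzyl)oxy]-4,4-dimethyl-6-oxoheptyl}-6-{(2S)-2-[(4-methoxybenzyl)oxy]but-3-en-2-yl}-2-oxo-5,6-dihydro-2H-pyran-4-yl trifluoromethanesulfonate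
Product: 20 (6R)-4-acetyl-3-{(3R)-3-[(4-methoxybenzyl)oxy]-4,4-dimethyl-6-oxoheptyl}-6-{(2S)-2-[(4-methoxybenzyl)oxy]but-3-en-2-yl}-5,6-dihydro-2H-pyran-2-one, via enol ether 19 (not isolated)
Conditions: tributyl(1-ethoxyvinyl)stannane, Pd(PPh3)4 (5 mol %), LiCl, CuI (10 mol %), THF, 65 °C; then 1 M HCl, THF, 0 °C
Reagents that add atoms: tributyl(1-ethoxyvinyl)stannane, CCCC[Sn](CCCC)(CCCC)C(=C)OCC; water, O
Why: Stille coupling at the electron-poor β-triflyloxy enoate followed by mild hydrolysis of the enol ether installs the acetyl group (C8 and C17) on C9.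

Step 14
Reactants: 20 (6R)-4-acetyl-3-{(3R)-3-[(4-methoxybenzyl)oxy]-4,4-dimethyl-6-oxoheptyl}-6-{(2S)-2-[(4-methoxybenzyl)oxy]but-3-en-2-yl}-5,6-dihydro-2H-pyran-2-one
Product: 23 (12R,13S)-3α,13-bis[(4-methoxybenzyl)oxy]-6-oxolabda-7,14-dien-20,12-olide, via spiro Michael adduct 21 (not isolated), via ketol 22 (not isolated)
Conditions: KOt-Bu (0.3 equiv), 4 Å MS, t-BuOH/THF, 0 → 40 °C; AcOH
Reagents that add atoms: none
Why: Reversible enolisation of the C6 methyl ketone lets its C5 enolate add 6-exo to C10 of the lactone- and acetyl-activated alkene (intramolecular Michael addition, ring A); after proton transfer the C7 enolate of the same ketone attacks the C8 carbonyl (6-enolendo aldol, ring B) and water is lost, so the closest known reaction type is a Robinson-type Michael/aldol-condensation cascade. C10 is set by the C12 stereocentre of the dihydropyranone: with the bulky C13 group pseudo-equatorial, perpendicular attack on C10 through a chair-like lactone ring is cis to that group, the same stereoelectronic preference that makes additions at C4 of 6-substituted dihydropyranones trans. C9 must carry its hydrogen on the α face because only a cis-fused δ-lactone can span C20 and the C11 arm, and C5 should equilibrate to the trans ring fusion through the C6 enolate. The step needs C10 and not C9 as the acceptor site, and C7-to-C8 and not C17-to-C6 aldol regiochemistry. The first is secured by six- versus seven-membered ring size and by the reversibility of conjugate addition, which funnels material into the irreversible condensation; the second by the congestion around C6 (flanked by C4 and C10) and by the greater stability of the 6-oxo-Δ7 enone. Closures of C7 or C17 onto the C20 carbonyl would be five-membered enolendo cyclisations and are disfavoured.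

Step 15
Reactants: 23 (12R,13S)-3α,13-bis[(4-methoxybenzyl)oxy]-6-oxolabda-7,14-dien-20,12-olide
Product: 24 (12R,13S)-7α,8α-epoxy-3α,13-bis[(4-methoxybenzyl)oxy]-6-oxolabd-14-en-20,12-olide
Conditions: t-BuOOH (decane solution), DBU, CH2Cl2, 0 °C → rt
Reagents that add atoms: tert-butyl hydroperoxide, CC(C)(C)OO
Why: Weitz–Scheffer nucleophilic epoxidation, in which the peroxide anion should add to C8 from the α face, anti to the axial C20 carbonyl and the lactone bridge, so that ring closure gives the 7α,8α-epoxide.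

Step 16
Reactants: 24 (12R,13S)-7α,8α-epoxy-3α,13-bis[(4-methoxybenzyl)oxy]-6-oxolabd-14-en-20,12-olide
Product: 25 (12R,13S)-8α-hydroxy-3α,13-bis[(4-methoxybenzyl)oxy]-6-oxolabd-14-en-20,12-olide
Conditions: SmI2 (2.5 equiv), THF/MeOH, −90 °C
Reagents that add atoms: none
Why: Reductive opening of the α,β-epoxy ketone by SmI2 cleaves only the C7–O bond next to the ketyl, so C8 keeps its α-oxygen and β-methyl, the arrangement a direct aldol would not be expected to give.

Step 17
Reactants: 25 (12R,13S)-8α-hydroxy-3α,13-bis[(4-methoxybenzyl)oxy]-6-oxolabd-14-en-20,12-olide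
Product: 26 (12R,13S)-3α,13-bis[(4-methoxybenzyl)oxy]labd-14-ene-6β,8α,12,20-tetraol
Conditions: LiAlH4, THF, 0 °C → rt; Fieser work-up
Reagents that add atoms: none
Why: Hydride reduction should attack the C6 ketone from the α face (the β face is blocked by axial C20 and the 4β-methyl) to give the axial 6β-alcohol, and it opens the lactone to the C20 and C12 alcohols.

Step 18
Reactants: 26 (12R,13S)-3α,13-bis[(4-methoxybenzyl)oxy]labd-14-ene-6β,8α,12,20-tetraol
Product: 27 (12R,13S)-6β,8α,12,20-tetraacetoxy-3α,13-bis[(4-methoxybenzyl)oxy]labd-14-ene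
Conditions: Ac2O, DMAP, pyridine, 60 °C
Reagents that add atoms: acetic anhydride, CC(=O)OC(C)=O
Why: DMAP-catalysed acylation under forcing conditions should acetylate all four free hydroxyls, including the tertiary 8α-OH and the hindered axial 6β-OH, while O3 and O13 stay masked as benzylic ethers.

Step 19
Reactants: 27 (12R,13S)-6β,8α,12,20-tetraacetoxy-3α,13-bis[(4-methoxybenzyl)oxy]labd-14-ene
Product: 28 (12R,13S)-6β,8α,12,20-tetraacetoxylabd-14-ene-3α,13-diol (CNP0292984.1)
Conditions: DDQ, CH2Cl2/pH 7 phosphate buffer, 0 °C → rt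
Reagents that add atoms: none
Why: Oxidative cleavage of both 4-methoxybenzyl ethers by DDQ (benzylic hydride abstraction, then hydrolysis) frees the 3α- and 13-hydroxyls under neutral conditions that should not disturb the four acetates, the vinyl group or the tertiary allylic alcohol.

**Compound list**

1 | 2,2-dimethylpent-4-enal | C=CCC(C)(C)C=O | starting material
2 | 2,2-dimethyl-4-oxopentanal | CC(=O)CC(C)(C)C=O | intermediate
3 | (5R)-5-hydroxy-4,4-dimethyloct-7-en-2-one | C=CC[C@@H](O)C(C)(C)CC(C)=O | intermediate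
4 | (5R)-5-[(4-methoxybenzyl)oxy]-4,4-dimethyloct-7-en-2-one | C=CC[C@@H](OCc1ccc(OC)cc1)C(C)(C)CC(C)=O | intermediate
5 | (3R)-3-[(4-methoxybenzyl)oxy]-4,4-dimethyl-6-oxoheptanal | O=CC[C@@H](OCc1ccc(OC)cc1)C(C)(C)CC(C)=O | intermediate
6 | 2-methyl-2-vinyloxirane (racemic) | CC1(C=C)CO1 | starting material
7 | 4-methoxybenzyl alcohol | COc1ccc(CO)cc1 | starting material
8 | (2R)-2-[(4-methoxybenzyl)oxy]-2-methylbut-3-en-1-ol | OC[C@](C)(OCc1ccc(OC)cc1)C=C | intermediate
9 | (2R)-2-[(4-methoxybenzyl)oxy]-2-methylbut-3-enal | O=C[C@](C)(OCc1ccc(OC)cc1)C=C | intermediate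
10 | (3R)-3-[(4-methoxybenzyl)oxy]-3-methylpent-1-en-4-yne | C#C[C@](C)(OCc1ccc(OC)cc1)C=C | intermediate
11 | (2S)-2-[(4-methoxybenzyl)oxy]-2-methylbut-3-ynal | C#C[C@](C)(OCc1ccc(OC)cc1)C=O | intermediate
12 | 1-methoxy-1,3-bis(trimethylsilyloxy)buta-1,3-diene | COC(O[Si](C)(C)C)=CC(=C)O[Si](C)(C)C | starting material
13 | methyl (5R,6S)-5-hydroxy-6-[(4-methoxybenzyl)oxy]-6-methyl-3-oxooct-7-ynoate (not isolated) | C#C[C@](C)(OCc1ccc(OC)cc1)[C@@H](CC(=O)CC(=O)OC)O | intermediate
14 | (6R)-4-hydroxy-6-{(2S)-2-[(4-methoxybenzyl)oxy]but-3-yn-2-yl}-5,6-dihydro-2H-pyran-2-one | C#C[C@](C)(OCc1ccc(OC)cc1)[C@H]1CC(O)=CC(=O)O1 | intermediate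
15 | (6R)-4-hydroxy-6-{(2S)-2-[(4-methoxybenzyl)oxy]but-3-en-2-yl}-5,6-dihydro-2H-pyran-2-one | C=C[C@](C)(OCc1ccc(OC)cc1)[C@H]1CC(O)=CC(=O)O1 | intermediate
16 | Knoevenagel adduct: (6R)-3-{(3R)-3-[(4-methoxybenzyl)oxy]-4,4-dimethyl-6-oxoheptylidene}-6-{(2S)-2-[(4-methoxybenzyl)oxy]but-3-en-2-yl}dihydro-2H-pyran-2,4(3H)-dione, alkene geometry not defined (not isolated) | C=C[C@](C)(OCc1ccc(OC)cc1)[C@H]1CC(=O)C(=CC[C@@H](OCc2ccc(OC)cc2)C(C)(C)CC(C)=O)C(=O)O1 | intermediate
17 | (6R)-4-hydroxy-3-{(3R)-3-[(4-methoxybenzyl)oxy]-4,4-dimethyl-6-oxoheptyl}-6-{(2S)-2-[(4-methoxybenzyl)oxy]but-3-en-2-yl}-5,6-dihydro-2H-pyran-2-one | C=C[C@](C)(OCc1ccc(OC)cc1)[C@H]1CC(O)=C(CC[C@@H](OCc2ccc(OC)cc2)C(C)(C)CC(C)=O)C(=O)O1 | intermediate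
18 | 4-triflate of 17: (6R)-3-{(3R)-3-[(4-methoxybenzyl)oxy]-4,4-dimethyl-6-oxoheptyl}-6-{(2S)-2-[(4-methoxybenzyl)oxy]but-3-en-2-yl}-2-oxo-5,6-dihydro-2H-pyran-4-yl trifluoromethanesulfonate | C=C[C@](C)(OCc1ccc(OC)cc1)[C@H]1CC(OS(=O)(=O)C(F)(F)F)=C(CC[C@@H](OCc2ccc(OC)cc2)C(C)(C)CC(C)=O)C(=O)O1 | intermediate
19 | 4-(1-ethoxyvinyl) analogue of 18 (not isolated) | C=C[C@](C)(OCc1ccc(OC)cc1)[C@H]1CC(C(=C)OCC)=C(CC[C@@H](OCc2ccc(OC)cc2)C(C)(C)CC(C)=O)C(=O)O1 | intermediate
20 | (6R)-4-acetyl-3-{(3R)-3-[(4-methoxybenzyl)oxy]-4,4-dimethyl-6-oxoheptyl}-6-{(2S)-2-[(4-methoxybenzyl)oxy]but-3-en-2-yl}-5,6-dihydro-2H-pyran-2-one | C=C[C@](C)(OCc1ccc(OC)cc1)[C@H]1CC(C(C)=O)=C(CC[C@@H](OCc2ccc(OC)cc2)C(C)(C)CC(C)=O)C(=O)O1 | intermediate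
21 | spiro Michael adduct: (12R,13S)-3α,13-bis[(4-methoxybenzyl)oxy]-6,8-dioxo-7,8-secolabd-14-en-20,12-olide, 5α-H, 9α-H, 10β-carbonyl (not isolated) | C=C[C@](C)(OCc1ccc(OC)cc1)[C@H]1C[C@@H](C(C)=O)[C@@]3(C(=O)O1)CC[C@@H](OCc4ccc(OC)cc4)C(C)(C)[C@@H]3C(C)=O | intermediate
22 | ketol: (12R,13S)-8-hydroxy-3α,13-bis[(4-methoxybenzyl)oxy]-6-oxolabd-14-en-20,12-olide, C8 epimers (not isolated) | C=C[C@](C)(OCc1ccc(OC)cc1)[C@H]1C[C@@H]2[C@@]3(C(=O)O1)CC[C@@H](OCc4ccc(OC)cc4)C(C)(C)[C@@H]3C(=O)CC2(C)O | intermediate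
23 | (12R,13S)-3α,13-bis[(4-methoxybenzyl)oxy]-6-oxolabda-7,14-dien-20,12-olide (5α-H, 9α-H, 10β-carbonyl) | C=C[C@](C)(OCc1ccc(OC)cc1)[C@H]1C[C@@H]2[C@@]3(C(=O)O1)CC[C@@H](OCc4ccc(OC)cc4)C(C)(C)[C@@H]3C(=O)C=C2C | intermediate
24 | (12R,13S)-7α,8α-epoxy-3α,13-bis[(4-methoxybenzyl)oxy]-6-oxolabd-14-en-20,12-olide | C=C[C@](C)(OCc1ccc(OC)cc1)[C@H]1C[C@@H]2[C@@]3(C(=O)O1)CC[C@@H](OCc4ccc(OC)cc4)C(C)(C)[C@@H]3C(=O)[C@H]5O[C@@]25C | intermediate
25 | (12R,13S)-8α-hydroxy-3α,13-bis[(4-methoxybenzyl)oxy]-6-oxolabd-14-en-20,12-olide | C=C[C@](C)(OCc1ccc(OC)cc1)[C@H]1C[C@@H]2[C@@]3(C(=O)O1)CC[C@@H](OCc4ccc(OC)cc4)C(C)(C)[C@@H]3C(=O)C[C@@]2(C)O | intermediate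
26 | (12R,13S)-3α,13-bis[(4-methoxybenzyl)oxy]labd-14-ene-6β,8α,12,20-tetraol | C=C[C@](C)(OCc1ccc(OC)cc1)[C@@H](C[C@@H]1[C@@]2(CO)CC[C@@H](OCc3ccc(OC)cc3)C(C)(C)[C@@H]2[C@H](O)C[C@@]1(C)O)O | intermediate
27 | (12R,13S)-6β,8α,12,20-tetraacetoxy-3α,13-bis[(4-methoxybenzyl)oxy]labd-14-ene | C=C[C@](C)(OCc1ccc(OC)cc1)[C@@H](C[C@@H]1[C@@]2(COC(C)=O)CC[C@@H](OCc3ccc(OC)cc3)C(C)(C)[C@@H]2[C@H](OC(C)=O)C[C@@]1(C)OC(C)=O)OC(C)=O | intermediate
28 | (12R,13S)-6β,8α,12,20-tetraacetoxylabd-14-ene-3α,13-diol (CNP0292984.1) | C=C[C@](C)(O)[C@@H](C[C@@H]1[C@@]2(COC(C)=O)CC[C@@H](O)C(C)(C)[C@@H]2[C@H](OC(C)=O)C[C@@]1(C)OC(C)=O)OC(C)=O | target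

**Step count and risks**

Total step count: 19. Longest linear sequence: 15 steps (steps 5–19, from 6).

Steps most likely to fail:

1. Step 14. Before the C5 enolate reaches C10, the base may remove a C11 proton of the unsaturated lactone and trigger β-elimination of the C12 carboxylate (ring opening to a dienoic acid). The congested C5–C10 bond may also revert by retro-Michael reaction faster than ring B closes, and any opening of the lactone frees C9 to epimerise. The fallback is an enamine-mediated annulation that needs no metal enolate. Setting out from 20, condensation with pyrrolidine and acetic acid (toluene, 4 Å MS, rt → 50 °C) should give the C5=C6 enamine of the side-chain ketone F1 in equilibrium with its C6=C7 isomer. Intramolecular enamine Michael addition to C10 and enamine aldol condensation onto C8 in the same flask should then lead to the unsaturated iminium acetate F2. Aqueous NaOAc/AcOH hydrolyses it, and the route is rejoined at 23.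

2. Step 9. Incomplete chelation (the ether oxygen sits on a quaternary carbon) would erode the facial selectivity at the aldehyde, and the Lewis acid may ionise the tertiary propargylic ether. The fallback is a catalyst-controlled vinylogous Mukaiyama aldol. Setting out from 11, 2,2-dimethyl-6-methylene-4-(trimethylsilyloxy)-4H-1,3-dioxine with Cu(OTf)2, Tol-BINAP (the enantiomer giving the 2R carbinol) and tetrabutylammonium difluorotriphenylsilicate in THF at −78 °C, followed by acidic work-up, would give the hydroxy dioxinone F3. Heating in toluene (110 °C) expels acetone, the acylketene is trapped by the hydroxyl, and the route is rejoined at 14.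

3. Step 15. The peroxide anion may add too slowly to the hindered, β,β-disubstituted C8 terminus, so that attack on the lactone carbonyl or base-induced deconjugation of the enone takes over. The fallback is a copper-catalysed conjugate borylation. Setting out from 23, B2pin2, CuCl, NaOt-Bu, bis[2-(diphenylphosphino)phenyl] ether and MeOH in THF should deliver boron to C8 from the α face and give the β-boryl ketone F4. NaBO3·4H2O (THF/H2O) oxidises the C–B bond with retention, and the route is rejoined at 25, bypassing 24.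

**Further compounds**

F1 | step 14 | pyrrolidine enamine of 20 at the side-chain ketone (C5=C6 regioisomer, geometry not defined) | C=C[C@](C)(OCc1ccc(OC)cc1)[C@H]1CC(C(C)=O)=C(CC[C@@H](OCc2ccc(OC)cc2)C(C)(C)C=C(C)N2CCCC2)C(=O)O1
F2 | step 14 | pyrrolidinium (C6 iminium) acetate of enone 23 | C=C[C@](C)(OCc1ccc(OC)cc1)[C@H]1C[C@@H]2[C@@]3(C(=O)O1)CC[C@@H](OCc4ccc(OC)cc4)C(C)(C)[C@@H]3C(=[N+]5CCCC5)C=C2C.CC(=O)[O-]
F3 | step 9 | 6-{(2R,3S)-2-hydroxy-3-[(4-methoxybenzyl)oxy]-3-methylpent-4-yn-1-yl}-2,2-dimethyl-4H-1,3-dioxin-4-one | C#C[C@](C)(OCc1ccc(OC)cc1)[C@@H](CC1=CC(=O)OC(C)(C)O1)O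
F4 | step 15 | (12R,13S)-3α,13-bis[(4-methoxybenzyl)oxy]-6-oxo-8α-(4,4,5,5-tetramethyl-1,3,2-dioxaborolan-2-yl)labd-14-en-20,12-olide | C=C[C@](C)(OCc1ccc(OC)cc1)[C@H]1C[C@@H]2[C@@]3(C(=O)O1)CC[C@@H](OCc4ccc(OC)cc4)C(C)(C)[C@@H]3C(=O)C[C@@]2(C)B5OC(C)(C)C(C)(C)O5
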